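**Retrosynthetic overview**
Feature: in ring B the C9 methine sits between the quaternary C10 (C20 methyl) and the exocyclic C8=C17 methylene, which is what an allylsilane leaves behind after attacking a C10 tertiary cation through C9.
1. C12–C13 (last): Negishi coupling of the C12 alkylzinc with 3-bromofuran-2(5H)-one attaches the butenolide.
2. C9–C10 (ring B, second ring): ionisation of the ring A C10 tertiary carbinol, capture by the (Z)-allylsilane and loss of silicon give C8=C17 and set C9 and C10.
3. C7–C8 and C8–C17: a 5-alkyl-2,3-dihydrofuran (from the C7 iodide) is opened by Me3SiCH2MgCl under nickel catalysis to the geometrically pure allylsilane.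
4. Ring A (first ring): Diels–Alder of the (5R)-menthyloxy butenolide with 1-acetoxybutadiene sets C4 and C5 and ties C19 to C6 as a cis lactone; the C10 carbinol comes from the ketone and MeMgBr.

Key step: step 17

Assumption: labdane numbering is used for all intermediates; 2,3-dihydrofuran, 3-bromofuran-2(5H)-one and all reagents are purchased, and the (5R) epimer of acetal 3 is taken to be separable from the (5S) epimer, which is recycled by acid equilibration.

**Step 1**
Reactants: 1 5-hydroxy-4-methylfuran-2(5H)-one; 2 (1R,2S,5R)-menthol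
Product: 3 (5R)-5-menthyloxy-4-methylfuran-2(5H)-one
Conditions: camphorsulfonic acid (cat.), toluene, reflux, Dean–Stark; crystallisation of the (5R) epimer
Reagents that add atoms: none
Why: Acid-catalysed acetalisation (pseudo-ester formation) of the hemiacetal lactone; the two C5 epimers are diastereomers, so the (5R) acetal that later steers the diene should be obtainable by crystallisation.

**Step 2**
Reactants: 3 (5R)-5-menthyloxy-4-methylfuran-2(5H)-one; 4 (E)-1-acetoxybuta-1,3-diene
Product: 5 Diels–Alder adduct (cis-fused menthyloxy lactone, C10 acetate, C1=C2)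
Conditions: 4 (4 equiv, commercial E/Z mixture), BHT (cat.), CH2Cl2, 1.2 GPa, 45 °C
Reagents that add atoms: none
Why: Diels–Alder reaction, run under pressure because the β-methyl group makes the butenolide a sluggish dienophile; the diene should add anti to the menthyloxy group (sets C4 and C5, C19 cis to C6) and its acetoxy terminus should bond to the lactone α-carbon (ortho rule), putting oxygen on C10, whose endo configuration is immaterial.

**Step 3**
Reactants: 5 Diels–Alder adduct
Product: 6 saturated adduct
Conditions: H2 (1 atm), 5% Rh/Al2O3, EtOAc, rt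
Reagents that add atoms: none
Why: Catalytic hydrogenation of the cis-disubstituted ring olefin; rhodium on alumina is chosen so that the allylic acetate is not hydrogenolysed.

**Step 4**
Reactants: 6 saturated adduct
Product: 9 cis-fused C10-hydroxy γ-lactone, via sodium aldehyde carboxylate 7 (not isolated), via sodium dihydroxy carboxylate 8 (not isolated)
Conditions: NaOH (aq.), MeOH, rt; NaBH4, 0 °C → rt; then 2 M HCl to pH 2
Reagents that add atoms: sodium hydroxide, [Na+].[OH-] (statistically supplies the lactone carbonyl oxygen)
Why: Saponification of the pseudo-ester and the acetate releases menthol and the C19 aldehyde (no α-hydrogen, so C4 cannot epimerise), NaBH4 reduction and acid lactonisation then give the lactone with C19 at the alcohol level and C6 at the acid level.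

**Step 5**
Reactants: 9 cis-fused C10-hydroxy γ-lactone
Product: 10 lactol
Conditions: i-Bu2AlH (2.3 equiv), CH2Cl2, −78 °C; aqueous potassium sodium tartrate
Reagents that add atoms: none
Why: Partial hydride reduction of a lactone; the tetrahedral aluminium alkoxide is stable at −78 °C, so reduction should stop at the lactol.

**Step 6**
Reactants: 10 lactol
Product: 12 vinyl diol, via open hydroxy aldehyde 11 (not isolated)
Conditions: Ph3PCH3Br, KOt-Bu, THF, 0 °C → rt
Reagents that add atoms: methyltriphenylphosphonium bromide, C[P+](c1ccccc1)(c1ccccc1)c1ccccc1.[Br-]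
Why: Wittig methylenation of the lactol through its open hydroxy aldehyde installs C7; the unstabilised ylide should add faster than it enolises the hindered C5 position, so C5 is kept.

**Step 7**
Reactants: 12 vinyl diol
Product: 13 C19 tert-butyldimethylsilyl ether
Conditions: t-BuMe2SiCl (1.05 equiv), imidazole, CH2Cl2, 0 °C
Reagents that add atoms: tert-butyldimethylsilyl chloride, CC(C)(C)[Si](C)(C)Cl
Why: Selective silylation of the primary C19 hydroxyl over the hindered secondary C10 hydroxyl.

**Step 8**
Reactants: 13 C19 silyl ether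
Product: 14 C10 ketone
Conditions: DMP (1,1,1-triacetoxy-1,2-benziodoxol-3(1H)-one), NaHCO3, CH2Cl2, 0 °C → rt
Reagents that add atoms: none
Why: Dess–Martin oxidation under buffered, near-neutral conditions, which should leave the β,γ-unsaturated ketone unconjugated and C5 unepimerised.

**Step 9**
Reactants: 14 C10 ketone
Product: 15 C10 tertiary carbinol (both C10 epimers)
Conditions: MeMgBr, CeCl3 (anhydrous), THF, −78 °C
Reagents that add atoms: methylmagnesium bromide, C[Mg]Br
Why: Organocerium-modified Grignard 1,2-addition, whose low basicity should suppress enolisation of the ketone at C5; the new C10 centre need not be controlled because both epimers give the same cation in step 17.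

**Step 10**
Reactants: 15 C10 tertiary carbinol
Product: 16 C10 triethylsilyl ether
Conditions: Et3SiOTf, 2,6-lutidine, CH2Cl2, −78 → 0 °C
Reagents that add atoms: triethylsilyl trifluoromethanesulfonate, CC[Si](CC)(CC)OS(=O)(=O)C(F)(F)F
Why: Silylation of a tertiary alcohol with a silyl triflate; it prevents the C10 alkoxide from displacing the C7 iodide (5-exo-tet ether formation) in step 12.

**Step 11**
Reactants: 16 C10 triethylsilyl ether
Product: 18 C7 iodide, via alkylzirconocene chloride 17 (not isolated)
Conditions: Cp2Zr(H)Cl (1.5 equiv), THF, rt; then I2, 0 °C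
Reagents that add atoms: iodine, II
Why: Hydrozirconation places zirconium on the terminal carbon of the vinyl group and iodinolysis of the C–Zr bond should give the primary iodide.

**Step 12**
Reactants: 18 C7 iodide; 19 2,3-dihydrofuran
Product: 21 5-alkyl-2,3-dihydrofuran, via 5-lithio-2,3-dihydrofuran 20 (not isolated)
Conditions: 19 (4 equiv), t-BuLi, THF, −78 → 0 °C; then 18, THF, −30 °C → rt
Reagents that add atoms: none
Why: α-Lithiation of the cyclic enol ether followed by SN2 alkylation with the unhindered primary iodide forms C7–C8 and fixes the future C8=C9 olefin inside a ring.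

**Step 13**
Reactants: 21 5-alkyl-2,3-dihydrofuran; 22 (trimethylsilyl)methylmagnesium chloride
Product: 23 (Z)-allylsilane homoallylic alcohol
Conditions: NiCl2(PPh3)2 (10 mol %), 22 (4 equiv, Et2O), toluene, 80 °C; aq. NH4Cl
Reagents that add atoms: none
Why: Nickel-catalysed Kumada-type coupling of a Grignard reagent with the vinylic C–O bond of the enol ether (the precatalyst is reduced in the flask to zerovalent nickel); substitution with retention should put the silylmethyl group cis to the hydroxyethyl chain, that is C7 trans to C11, and the Grignard reagent has no β-hydrogen.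

**Step 14**
Reactants: 23 (Z)-allylsilane homoallylic alcohol
Product: 24 triol
Conditions: Bu4NF, THF, 0 → 40 °C
Reagents that add atoms: none
Why: Fluoride desilylation of both silyl ethers; the allylic C–Si bond should survive because no electrophile is present.

**Step 15**
Reactants: 24 triol
Product: 25 C12 tert-butyldiphenylsilyl ether
Conditions: t-BuPh2SiCl (1.05 equiv), imidazole, CH2Cl2, −20 → 0 °C
Reagents that add atoms: tert-butyldiphenylsilyl chloride, CC(C)(C)[Si](Cl)(c1ccccc1)c1ccccc1
Why: Selective silylation of the unhindered primary C12 hydroxyl; the neopentyl C19 and tertiary C10 hydroxyls should react far more slowly with the bulky chloride.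

**Step 16**
Reactants: 25 C12 silyl ether
Product: 26 cyclisation precursor (C19 acetate, free C10 carbinol)
Conditions: Ac2O, pyridine, DMAP (cat.), CH2Cl2, 0 °C
Reagents that add atoms: acetic anhydride, CC(=O)OC(C)=O
Why: Acylation of the primary C19 alcohol; the tertiary C10 alcohol is inert under these conditions.

**Step 17**
Reactants: 26 cyclisation precursor
Product: 28 19-acetoxy-ent-labd-8(17)-ene C12 silyl ether, via C10 tertiary carbocation 27 (not isolated)
Conditions: BF3·OEt2 (1.5 equiv), CH2Cl2, −78 → −30 °C; Et3N, then aq. NaHCO3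
Reagents that add atoms: none
Why: BF3·OEt2 ionises the C10 carbinol (either epimer) to the planar tertiary cation, the γ-carbon C9 of the tethered allylsilane attacks it, and the β-silyl cation at C8 loses Me3Si to leave the C8=C17 methylene. The closest known reaction type is the Lewis-acid-induced cation–olefin cyclisation of a tertiary carbinol terminated by an allylsilane (intramolecular Sakurai-type alkylation), in effect the second ring closure of a polyene cyclisation run stepwise. Ring B closes in the 6-endo-trig mode, both olefinic carbons C8 and C9 ending up in the ring. C10 is controlled by the existing C5 centre through a chair transition state: the C6 tether is equatorial on ring A and C9 bonds equatorially, which leaves the C20 methyl axial and the fusion trans, while the axial C19 acetoxymethyl group shields the axial trajectory that would give the cis-decalin. C9 is controlled by the olefin geometry: with C7 and C11 trans across C8=C9, C11 takes the equatorial position of the chair, so H9 ends cis to H5. The step needs C–C bond formation to outrun proton loss and protodesilylation, which the nucleophilic 2-substituted allylsilane, the six-membered transition state and the low temperature should secure, and C19 is an acetate because a free hydroxyl would capture the cation as a cyclic ether.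

**Step 18**
Reactants: 28 bicyclic C12 silyl ether
Product: 29 C12 alcohol
Conditions: Bu4NF, AcOH (1:1), THF, rt
Reagents that add atoms: none
Why: Fluoride desilylation buffered with acetic acid so that the C19 acetate is neither cleaved nor transferred.

**Step 19**
Reactants: 29 C12 alcohol
Product: 30 C12 iodide
Conditions: I2, PPh3, imidazole, CH2Cl2, 0 °C → rt
Reagents that add atoms: iodine, II
Why: Appel-type iodination, an SN2 displacement of the alkoxyphosphonium ion at the unhindered primary C12.

**Step 20**
Reactants: 30 C12 iodide; 31 3-bromofuran-2(5H)-one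
Product: 33 19-acetoxy-ent-labda-8(17),13-dien-16,15-olide (target), via C12 alkylzinc iodide 32 (not isolated)
Conditions: Zn dust (activated), LiCl, THF, 40 °C; then 31, Pd(PPh3)4 (5 mol %), THF, rt → 50 °C
Reagents that add atoms: none
Why: Zinc insertion into the primary C–I bond followed by Negishi coupling (oxidative addition into the activated vinylic C–Br bond, alkyl transfer from zinc, reductive elimination) should form C12–C13; the mild organozinc tolerates the acetate, the lactone and the exocyclic olefin.

**Compound list**
1 | 5-hydroxy-4-methylfuran-2(5H)-one | CC1=CC(=O)OC1O | starting material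
2 | (1R,2S,5R)-menthol | CC(C)[C@@H]1CC[C@@H](C)C[C@H]1O | starting material
3 | (5R)-5-{[(1R,2S,5R)-5-methyl-2-(propan-2-yl)cyclohexyl]oxy}-4-methylfuran-2(5H)-one | CC(C)[C@@H]1CC[C@@H](C)C[C@H]1O[C@@H]1OC(=O)C=C1C | intermediate
4 | (E)-1-acetoxybuta-1,3-diene | CC(=O)O/C=C/C=C | starting material
5 | Diels–Alder adduct: cis-fused menthyloxy lactone on ring A with C1=C2; C10 acetate, C6 and C19 all cis, C18 methyl and menthyloxy on the other face | CC(C)[C@@H]1CC[C@@H](C)C[C@H]1O[C@@H]1OC(=O)[C@H]2[C@@H](OC(C)=O)C=CC[C@@]12C | intermediate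
6 | saturated adduct (ring A hydrogenated, otherwise as 5) | CC(C)[C@@H]1CC[C@@H](C)C[C@H]1O[C@@H]1OC(=O)[C@H]2[C@@H](OC(C)=O)CCC[C@@]12C | intermediate
7 | sodium 2-formyl-6-hydroxy-2-methylcyclohexane-1-carboxylate (C19 aldehyde, C6 carboxylate, all-cis) | O[C@H]1CCC[C@@](C)(C=O)[C@H]1C(=O)[O-].[Na+] | intermediate
8 | sodium 6-hydroxy-2-(hydroxymethyl)-2-methylcyclohexane-1-carboxylate | O[C@H]1CCC[C@@](C)(CO)[C@H]1C(=O)[O-].[Na+] | intermediate
9 | 7-hydroxy-3a-methylhexahydro-2-benzofuran-1(3H)-one (cis ring fusion, hydroxyl cis to the lactone) | O[C@H]1CCC[C@@]2(C)COC(=O)[C@@H]12 | intermediate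
10 | 3a-methyloctahydro-2-benzofuran-1,7-diol (lactol, anomer mixture) | O[C@H]1CCC[C@@]2(C)COC(O)[C@@H]12 | intermediate
11 | 2-hydroxy-6-(hydroxymethyl)-6-methylcyclohexane-1-carbaldehyde (open form of 10) | O[C@H]1CCC[C@@](C)(CO)[C@H]1C=O | intermediate
12 | 3-(hydroxymethyl)-3-methyl-2-vinylcyclohexan-1-ol (vinyl, C19 and C10 hydroxyl all cis) | O[C@H]1CCC[C@@](C)(CO)[C@H]1C=C | intermediate
13 | C19 tert-butyldimethylsilyl ether of 12 | O[C@H]1CCC[C@@](C)(CO[Si](C)(C)C(C)(C)C)[C@H]1C=C | intermediate
14 | 3-[(tert-butyldimethylsilyloxy)methyl]-3-methyl-2-vinylcyclohexan-1-one | O=C1CCC[C@@](C)(CO[Si](C)(C)C(C)(C)C)[C@H]1C=C | intermediate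
15 | C10 tertiary carbinol (1-methylcyclohexanol, C10 epimers) | CC1(O)CCC[C@@](C)(CO[Si](C)(C)C(C)(C)C)[C@H]1C=C | intermediate
16 | C10 triethylsilyl ether of 15 | CC[Si](CC)(CC)OC1(C)CCC[C@@](C)(CO[Si](C)(C)C(C)(C)C)[C@H]1C=C | intermediate
17 | C7 alkylzirconocene chloride | CC[Si](CC)(CC)OC1(C)CCC[C@@](C)(CO[Si](C)(C)C(C)(C)C)[C@H]1CC[Zr](Cl)(C1C=CC=C1)C1C=CC=C1 | intermediate
18 | C7 iodide (C5 2-iodoethyl chain) | CC[Si](CC)(CC)OC1(C)CCC[C@@](C)(CO[Si](C)(C)C(C)(C)C)[C@H]1CCI | intermediate
19 | 2,3-dihydrofuran | C1CC=CO1 | starting material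
20 | 5-lithio-2,3-dihydrofuran | [Li]C1=CCCO1 | intermediate
21 | 5-alkyl-2,3-dihydrofuran (ring carbons become C8, C9, C11, C12) | CC[Si](CC)(CC)OC1(C)CCC[C@@](C)(CO[Si](C)(C)C(C)(C)C)[C@H]1CCC1=CCCO1 | intermediate
22 | (trimethylsilyl)methylmagnesium chloride | C[Si](C)(C)C[Mg]Cl | starting material
23 | (Z)-allylsilane with free C12 hydroxyl (C7 and C11 trans) | CC[Si](CC)(CC)OC1(C)CCC[C@@](C)(CO[Si](C)(C)C(C)(C)C)[C@H]1CC/C(C[Si](C)(C)C)=C/CCO | intermediate
24 | triol (C10, C12, C19 hydroxyls), (Z)-allylsilane | CC1(O)CCC[C@@](C)(CO)[C@H]1CC/C(C[Si](C)(C)C)=C/CCO | intermediate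
25 | C12 tert-butyldiphenylsilyl ether diol | CC1(O)CCC[C@@](C)(CO)[C@H]1CC/C(C[Si](C)(C)C)=C/CCO[Si](c1ccccc1)(c1ccccc1)C(C)(C)C | intermediate
26 | cyclisation precursor: ring A C10 carbinol (C10 epimers), C19 acetate, (Z)-allylsilane, C12 silyl ether | CC1(O)CCC[C@@](C)(COC(C)=O)[C@H]1CC/C(C[Si](C)(C)C)=C/CCO[Si](c1ccccc1)(c1ccccc1)C(C)(C)C | intermediate
27 | C10 tertiary carbocation | C[C+]1CCC[C@@](C)(COC(C)=O)[C@H]1CC/C(C[Si](C)(C)C)=C/CCO[Si](c1ccccc1)(c1ccccc1)C(C)(C)C | intermediate
28 | 19-acetoxy-ent-labd-8(17)-ene core (13,14,15,16-tetranor) with C12 tert-butyldiphenylsilyl ether; trans-decalin, C19 and C20 cis, H5 and H9 cis | C=C1CC[C@@H]2[C@](C)(COC(C)=O)CCC[C@@]2(C)[C@@H]1CCO[Si](c1ccccc1)(c1ccccc1)C(C)(C)C | intermediate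
29 | C12 alcohol | C=C1CC[C@@H]2[C@](C)(COC(C)=O)CCC[C@@]2(C)[C@@H]1CCO | intermediate
30 | C12 iodide | C=C1CC[C@@H]2[C@](C)(COC(C)=O)CCC[C@@]2(C)[C@@H]1CCI | intermediate
31 | 3-bromofuran-2(5H)-one | O=C1OCC=C1Br | starting material
32 | C12 alkylzinc iodide | C=C1CC[C@@H]2[C@](C)(COC(C)=O)CCC[C@@]2(C)[C@@H]1CC[Zn]I | intermediate
33 | 19-acetoxy-ent-labda-8(17),13-dien-16,15-olide | C=C1CC[C@@H]2[C@](C)(COC(C)=O)CCC[C@@]2(C)[C@@H]1CCC1=CCOC1=O | target

**Step count**
Total: 20 steps. Longest linear sequence: 20 steps (1 → 33); compounds 4, 19, 22 and 31 enter as purchased materials.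

**Steps most likely to fail**

Step 17 (key step). Proton loss from the C10 cation to ring A olefins, or capture on the axial face to give the cis ring fusion, may outrun the wanted closure, and acid set free would then protodesilylate the allylsilane. The fallback changes the way the cation is made: it sets out from iodide 18 and comes back at 28. Both silyl ethers of 18 are removed (aqueous HF, MeCN) and the diol is closed with catalytic p-TsOH in CH2Cl2 to the bridged C10–O–C19 ether iodide F1. This compound needs no protecting group. Alkylation of 20 with F1 should give the bridged ether dihydrofuran F2, NiCl2(PPh3)2 with 22 the bridged ether allylsilane alcohol F3, and t-BuPh2SiCl/imidazole its C12 silyl ether F4. TiCl4 (CH2Cl2, −78 °C) then opens the tertiary C–O bond of the ether. Because the leaving alkoxide stays tethered at C4, ion-pair return re-forms F4 rather than an olefin, so the cation is offered to the allylsilane repeatedly and no acetate neighbours it. Closure should give the 19-hydroxy bicycle F5, which Ac2O/pyridine converts into 28.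

Step 2. The β-methyl group may slow the cycloaddition so much that the diene polymerises first, and forcing it may erode the facial and regiochemical bias. The fallback builds ring A without a cycloaddition and replaces the whole opening (compounds 1–8), so it sets out not from an intermediate but from purchased 3-methylcyclohex-2-en-1-one, and it comes back at 9. Conjugate addition of PhB(OH)2 catalysed by Pd(OCOCF3)2 and (S)-t-BuPyOx should give (R)-3-methyl-3-phenylcyclohexan-1-one F6, which sets C4. RuCl3/NaIO4 degrades the arene to the keto acid F7. LiAlH4 gives the diol F8, and NaOCl/AcOH reoxidises only the secondary alcohol to the hydroxy ketone F9. ClCO2Me/pyridine gives the methyl carbonate F10. NaH in THF should then effect the intramolecular Claisen (Dieckmann-type) acylation at C5, the only enolate position that closes a five-membered lactone, to the cis-fused β-keto lactone F11. NaBH4, delivering hydride from the convex face, should give 9.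

Step 20. Slow alkyl transfer from zinc, β-hydride elimination from the alkylpalladium intermediate or metal-induced degradation of the bromobutenolide may divert the coupling. The fallback builds the butenolide by enolate alkylation instead: it sets out from iodide 30 and comes back at 33. The lithium enolate of 3-(phenylsulfanyl)oxolan-2-one (LiN(i-Pr)2, THF/HMPA, −78 → 0 °C) is alkylated with 30 to the α-alkyl-α-phenylsulfanyl lactone F12. mCPBA (1 equiv, −78 °C, where the exocyclic olefin is not epoxidised) gives the sulfoxide F13. Its thermal syn-elimination toward the ring methylene (toluene, 110 °C, CaCO3) should give 33.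

**Further compounds**
F1 | step 17 | bridged C10–O–C19 ether iodide | C[C@@]12CCC[C@@](C)(CO1)[C@H]2CCI
F2 | step 17 | bridged ether 5-alkyl-2,3-dihydrofuran | C[C@@]12CCC[C@@](C)(CO1)[C@H]2CCC1=CCCO1
F3 | step 17 | bridged ether (Z)-allylsilane alcohol | C[C@@]12CCC[C@@](C)(CO1)[C@H]2CC/C(C[Si](C)(C)C)=C/CCO
F4 | step 17 | bridged ether (Z)-allylsilane C12 tert-butyldiphenylsilyl ether | C[C@@]12CCC[C@@](C)(CO1)[C@H]2CC/C(C[Si](C)(C)C)=C/CCO[Si](c1ccccc1)(c1ccccc1)C(C)(C)C
F5 | step 17 | 19-hydroxy-ent-labd-8(17)-ene core with C12 silyl ether | C=C1CC[C@@H]2[C@](C)(CO)CCC[C@@]2(C)[C@@H]1CCO[Si](c1ccccc1)(c1ccccc1)C(C)(C)C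
F6 | step 2 | (R)-3-methyl-3-phenylcyclohexan-1-one | O=C1CCC[C@@](C)(c2ccccc2)C1
F7 | step 2 | 1-methyl-3-oxocyclohexane-1-carboxylic acid | O=C1CCC[C@@](C)(C(=O)O)C1
F8 | step 2 | 3-(hydroxymethyl)-3-methylcyclohexan-1-ol (C10 epimers) | OC1CCC[C@@](C)(CO)C1
F9 | step 2 | 3-(hydroxymethyl)-3-methylcyclohexan-1-one | O=C1CCC[C@@](C)(CO)C1
F10 | step 2 | methyl (1-methyl-3-oxocyclohexyl)methyl carbonate | O=C1CCC[C@@](C)(COC(=O)OC)C1
F11 | step 2 | 3a-methyltetrahydro-2-benzofuran-1,7(3H,7aH)-dione (cis-fused β-keto lactone) | O=C1CCC[C@@]2(C)COC(=O)[C@@H]12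
F12 | step 20 | α-alkyl-α-phenylsulfanyl lactone (C13 epimers) | C=C1CC[C@@H]2[C@](C)(COC(C)=O)CCC[C@@]2(C)[C@@H]1CCC1(Sc2ccccc2)CCOC1=O
F13 | step 20 | corresponding sulfoxide | C=C1CC[C@@H]2[C@](C)(COC(C)=O)CCC[C@@]2(C)[C@@H]1CCC1(S(=O)c2ccccc2)CCOC1=O
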